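## Retrosynthetic overview

1. Target 17 ⇐ cis‑diol 15 (ortho ester opening leaves the cinnamate on the axial O3); (13Z)‑enoate ⇐ ynoate 13 (syn‑methylcupration) ⇐ methyl ketone 10.
2. 7‑Ene and side‑chain ketone ⇐ δ‑lactone 7 (MeLi opening, exo‑selective dehydration, H‑atom‑transfer isomerisation).
3. 2α,3α‑Diol ⇐ 2‑ene 5 (α‑face OsO4) ⇐ 3β‑aryl sulfide 3 (sulfoxide syn‑elimination).
4. Key step: 3 ⇐ achiral farnesylacetic acid 2 by catalytic enantioselective sulfenium‑initiated bicyclisation; ring A, then ring B, then the lactone ring close in one cascade. This replaces the usual epoxide‑initiated cyclisation or a sclareol‑type semisynthesis.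
5. 2 ⇐ (2E,6E)‑farnesyl bromide 1 + acetic acid.

Labdane numbering and α/β descriptors are used for all bicyclic compounds (10β‑Me, 5α‑H, 9α‑H throughout).

Assumption: the (R)‑configured catalyst gives the (3S), 10β‑methyl series; if the sense proves opposite, the (S)‑catalyst is used and nothing else changes.

## Route

Step 1
Reactants: 1 (2E,6E)-farnesyl bromide
Product: 2 (4E,8E)-5,9,13-trimethyltetradeca-4,8,12-trienoic acid (farnesylacetic acid)
Conditions: AcOH, LiN(iPr)2 (2.2 equiv), THF/DMPU, 0 to 40 °C; then 1, 0 °C to rt; aq HCl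
Reagents that add atoms: acetic acid, CC(=O)O (used as its dilithio dianion)
Why: SN2 alkylation of the acetic acid dianion at the primary allylic bromide extends the chain by two carbons in one step, leaves both E‑alkenes untouched and creates no stereocentre.

Step 2
Reactants: 2 (4E,8E)-5,9,13-trimethyltetradeca-4,8,12-trienoic acid
Product: 3 3β-[(2,6-diisopropylphenyl)thio]-14,15,16-trinorlabdan-13,8α-olide
Conditions: N-[(2,6-diisopropylphenyl)thio]succinimide (1.1 equiv), (R)-4-(diisopropylamino)-3,5-dimethyl-4,5-dihydro-3H-dinaphtho[2,1-d:1',2'-f][1,3,2]diazaphosphepine 4-selenide (10 mol%), (CF3)2CHOH, 0 °C to rt; product recrystallised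
Reagents that add atoms: N-[(2,6-diisopropylphenyl)thio]succinimide, O=C1CCC(=O)N1Sc1c(C(C)C)cccc1C(C)C
Why: Proposed new method: Lewis‑base‑catalysed enantioselective sulfenocyclisation extended to an acid‑terminated triene, in which the chiral selenophosphoramide–ArS+ adduct delivers sulfur to one face of the most accessible and electron‑rich terminal isopropylidene alkene (setting C3), the next alkene opens the thiiranium anti at its tertiary carbon through a chair–chair array (sulfur equatorial 3β, trans ring fusion at C5/C10, 9α‑H) and the carboxylic acid traps the C8 cation anti (8α‑O) to close the δ‑lactone; the closest known reactions are the same catalytic sulfenocyclisation of homogeranylarenes and geranylphenols and the catalytic sulfenolactonisation of alkenoic acids.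

Step 3
Reactants: 3 3β-[(2,6-diisopropylphenyl)thio]-14,15,16-trinorlabdan-13,8α-olide
Product: 5 14,15,16-trinorlabd-2-en-13,8α-olide, via sulfoxide 4 (not isolated)
Conditions: mCPBA (1.0 equiv), CH2Cl2, −78 °C; then NaHCO3, toluene, 110 °C
Reagents that add atoms: mCPBA, O=C(OO)c1cccc(Cl)c1 (its oxygen is carried only by 4 and leaves again with the sulfur)
Why: S‑oxidation followed by thermal sulfoxide syn‑elimination can only remove a C2 hydrogen because C4 is quaternary, so the 2‑ene forms regiospecifically and no stereocentre is touched.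

Step 4
Reactants: 5 14,15,16-trinorlabd-2-en-13,8α-olide
Product: 6 2α,3α-dihydroxy-14,15,16-trinorlabdan-13,8α-olide
Conditions: OsO4 (5 to 10 mol%), NMO, acetone/H2O, rt to 40 °C
Reagents that add atoms: N-methylmorpholine N-oxide, C[N+]1([O-])CCOCC1; water, O (both oxygens are passed on through catalytic OsO4, O=[Os](=O)(=O)=O)
Why: Upjohn syn‑dihydroxylation occurs from the α face because the β face of ring A is blocked by the two 1,3‑diaxial methyl groups (4β and 10β), which sets C2 and C3 together as the 2α,3α‑cis‑diol while ring B carries no competing alkene.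

Step 5
Reactants: 6 2α,3α-dihydroxy-14,15,16-trinorlabdan-13,8α-olide
Product: 7 2α,3α-(isopropylidenedioxy)-14,15,16-trinorlabdan-13,8α-olide
Conditions: Me2C(OMe)2, PPTS (cat.), CH2Cl2, rt
Reagents that add atoms: 2,2-dimethoxypropane, COC(C)(C)OC
Why: Acid‑catalysed transketalisation of the cis‑diol gives the cis‑fused dioxolane, which protects both hydroxyls through the organometallic steps that follow.

Step 6
Reactants: 7 2α,3α-(isopropylidenedioxy)-14,15,16-trinorlabdan-13,8α-olide
Product: 8 8α-hydroxy-2α,3α-(isopropylidenedioxy)-14,15-dinorlabdan-13-one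
Conditions: MeLi (1.2 equiv), THF, −78 °C; then H2O
Reagents that add atoms: methyllithium, [Li]C
Why: Addition of MeLi to the δ‑lactone stops at the lithium hemiketal at low temperature, so work‑up gives the hydroxy methyl ketone (lactone‑to‑ketone mono‑addition) with C8 unchanged.

Step 7
Reactants: 8 8α-hydroxy-2α,3α-(isopropylidenedioxy)-14,15-dinorlabdan-13-one
Product: 9 2α,3α-(isopropylidenedioxy)-14,15-dinorlabd-8(17)-en-13-one
Conditions: SOCl2, pyridine, CH2Cl2, −78 °C
Reagents that add atoms: none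
Why: In this chlorosulfite E2 dehydration the equatorial 8α‑oxygen has no anti‑periplanar ring hydrogen, so pyridine removes a C17 methyl hydrogen and the exocyclic alkene predominates, while any 7‑ene formed is already the product of the next step.

Step 8
Reactants: 9 2α,3α-(isopropylidenedioxy)-14,15-dinorlabd-8(17)-en-13-one
Product: 10 2α,3α-(isopropylidenedioxy)-14,15-dinorlabd-7-en-13-one
Conditions: Co(salen)Cl (3 mol%; salen = N,N'-bis(3,5-di-tert-butylsalicylidene)-1,2-cyclohexanediaminate), PhSiH3 (6 mol%), benzene, rt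
Reagents that add atoms: none
Why: In this cobalt‑hydride hydrogen‑atom‑transfer alkene isomerisation, reversible H‑atom addition to the 1,1‑disubstituted alkene gives the tertiary C8 radical, and the cobalt then abstracts hydrogen from the accessible C7 methylene rather than the hindered C9 methine next to the quaternary carbon, giving the trisubstituted 7‑ene without touching C9, the ketone or the acetonide.

Step 9
Reactants: 10 2α,3α-(isopropylidenedioxy)-14,15-dinorlabd-7-en-13-one
Product: 13 methyl 2α,3α-(isopropylidenedioxy)-16-norlabd-7-en-13-yn-15-oate, via enol phosphate 11 (not isolated), via lithium acetylide 12 (not isolated)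
Conditions: LiN(iPr)2 (1.1 equiv), THF, −78 °C; ClP(O)(OEt)2, −78 °C to rt; LiN(iPr)2 (2.3 equiv), −78 °C to rt; ClCO2Me (3 equiv), −78 °C
Reagents that add atoms: diethyl chlorophosphate, CCOP(=O)(Cl)OCC (in 11 only); methyl chloroformate, COC(=O)Cl
Why: Negishi one‑pot alkyne synthesis from a methyl ketone (kinetic methyl‑side enolisation, O‑phosphorylation, base‑induced elimination) delivers the terminal acetylide, which is C‑acylated by methyl chloroformate to the ynoate.

Step 10
Reactants: 13 methyl 2α,3α-(isopropylidenedioxy)-16-norlabd-7-en-13-yn-15-oate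
Product: 14 methyl (13Z)-2α,3α-(isopropylidenedioxy)labda-7,13-dien-15-oate
Conditions: Me2CuLi (1.5 equiv, from MeLi and CuI), THF, −78 °C; MeOH then aq NH4Cl at −78 °C
Reagents that add atoms: lithium dimethylcuprate, [Li+].C[Cu-]C
Why: Stereospecific syn‑carbocupration of the ynoate at −78 °C with cold protonation puts the new methyl cis to hydrogen and therefore trans to the ester, which is exactly the (13Z) geometry of the target.

Step 11
Reactants: 14 methyl (13Z)-2α,3α-(isopropylidenedioxy)labda-7,13-dien-15-oate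
Product: 15 methyl (13Z)-2α,3α-dihydroxylabda-7,13-dien-15-oate
Conditions: AcOH/H2O 4:1, 40 °C
Reagents that add atoms: none
Why: Mild aqueous acid hydrolysis of the acetonide frees the cis‑diol without moving either trisubstituted alkene or touching the methyl ester.

Step 12
Reactants: 15 methyl (13Z)-2α,3α-dihydroxylabda-7,13-dien-15-oate
Product: 17 methyl (13Z)-3α-[(E)-cinnamoyloxy]-2α-hydroxylabda-7,13-dien-15-oate, via cyclic ortho ester 16 (not isolated)
Conditions: (E)-PhCH=CHC(OMe)3 (3 equiv), CSA (5 mol%), CH2Cl2, rt; then AcOH/H2O 4:1, rt, short; neutral work‑up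
Reagents that add atoms: trimethyl orthocinnamate, COC(OC)(OC)/C=C/c1ccccc1; water, O (becomes the ester carbonyl oxygen)
Why: Ortho ester exchange gives the cyclic 2,3‑orthocinnamate, and its kinetically controlled acid hydrolysis opens the dioxolanium so that the acyl group stays on the axial oxygen (O3) and the equatorial 2α‑OH is released (stereoelectronic rule for ortho esters of cis axial/equatorial diols), giving the target without a protecting group.

## Compound list

1 | (2E,6E)-farnesyl bromide | CC(C)=CCC/C(C)=C/CC/C(C)=C/CBr | starting material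
2 | (4E,8E)-5,9,13-trimethyltetradeca-4,8,12-trienoic acid | CC(C)=CCC/C(C)=C/CC/C(C)=C/CCC(=O)O | intermediate
3 | 3β-[(2,6-diisopropylphenyl)thio]-14,15,16-trinorlabdan-13,8α-olide | O=C1CC[C@H]2[C@](C)(O1)CC[C@H]3C(C)(C)[C@@H](Sc4c(C(C)C)cccc4C(C)C)CC[C@]23C | intermediate
4 | 3β-[(2,6-diisopropylphenyl)sulfinyl]-14,15,16-trinorlabdan-13,8α-olide (both sulfur epimers) | O=C1CC[C@H]2[C@](C)(O1)CC[C@H]3C(C)(C)[C@@H](S(=O)c4c(C(C)C)cccc4C(C)C)CC[C@]23C | intermediate
5 | 14,15,16-trinorlabd-2-en-13,8α-olide | O=C1CC[C@H]2[C@](C)(O1)CC[C@H]3C(C)(C)C=CC[C@]23C | intermediate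
6 | 2α,3α-dihydroxy-14,15,16-trinorlabdan-13,8α-olide | O=C1CC[C@H]2[C@](C)(O1)CC[C@H]3C(C)(C)[C@H](O)[C@H](O)C[C@]23C | intermediate
7 | 2α,3α-(isopropylidenedioxy)-14,15,16-trinorlabdan-13,8α-olide | O=C1CC[C@H]2[C@](C)(O1)CC[C@H]3C(C)(C)[C@H](OC4(C)C)[C@H](O4)C[C@]23C | intermediate
8 | 8α-hydroxy-2α,3α-(isopropylidenedioxy)-14,15-dinorlabdan-13-one | CC(=O)CC[C@H]1[C@](C)(O)CC[C@H]2C(C)(C)[C@H](OC3(C)C)[C@H](O3)C[C@]12C | intermediate
9 | 2α,3α-(isopropylidenedioxy)-14,15-dinorlabd-8(17)-en-13-one | CC(=O)CC[C@H]1C(=C)CC[C@H]2C(C)(C)[C@H](OC3(C)C)[C@H](O3)C[C@]12C | intermediate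
10 | 2α,3α-(isopropylidenedioxy)-14,15-dinorlabd-7-en-13-one | CC(=O)CC[C@H]1C(C)=CC[C@H]2C(C)(C)[C@H](OC3(C)C)[C@H](O3)C[C@]12C | intermediate
11 | diethyl 2α,3α-(isopropylidenedioxy)-14,15-dinorlabda-7,13(16)-dien-13-yl phosphate | C=C(OP(=O)(OCC)OCC)CC[C@H]1C(C)=CC[C@H]2C(C)(C)[C@H](OC3(C)C)[C@H](O3)C[C@]12C | intermediate
12 | [2α,3α-(isopropylidenedioxy)-15,16-dinorlabd-7-en-13-yn-14-yl]lithium | [Li]C#CCC[C@H]1C(C)=CC[C@H]2C(C)(C)[C@H](OC3(C)C)[C@H](O3)C[C@]12C | intermediate
13 | methyl 2α,3α-(isopropylidenedioxy)-16-norlabd-7-en-13-yn-15-oate | COC(=O)C#CCC[C@H]1C(C)=CC[C@H]2C(C)(C)[C@H](OC3(C)C)[C@H](O3)C[C@]12C | intermediate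
14 | methyl (13Z)-2α,3α-(isopropylidenedioxy)labda-7,13-dien-15-oate | COC(=O)/C=C(/C)CC[C@H]1C(C)=CC[C@H]2C(C)(C)[C@H](OC3(C)C)[C@H](O3)C[C@]12C | intermediate
15 | methyl (13Z)-2α,3α-dihydroxylabda-7,13-dien-15-oate | COC(=O)/C=C(/C)CC[C@H]1C(C)=CC[C@H]2C(C)(C)[C@H](O)[C@H](O)C[C@]12C | intermediate
16 | methyl (13Z)-2α,3α-[(1-methoxy-3-phenylprop-2-en-1-ylidene)dioxy]labda-7,13-dien-15-oate (cyclic orthocinnamate, both epimers at the ortho ester carbon) | COC(=O)/C=C(/C)CC[C@H]1C(C)=CC[C@H]2C(C)(C)[C@H](OC3(OC)/C=C/c4ccccc4)[C@H](O3)C[C@]12C | intermediate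
17 | methyl (13Z)-3α-[(E)-cinnamoyloxy]-2α-hydroxylabda-7,13-dien-15-oate (2R,3S,5R,9S,10R) | COC(=O)/C=C(/C)CC[C@H]1C(C)=CC[C@H]2C(C)(C)[C@H](OC(=O)/C=C/c3ccccc3)[C@H](O)C[C@]12C | target

## Step count and risk

Total step count: 12. Longest linear sequence: 12 steps (1 to 17, fully linear).

Steps most likely to fail:

**Step 2 (key bicyclisation).** The risks are sulfur transfer to the acid‑proximal alkene (direct sulfenolactonisation), termination by proton loss instead of lactone closure, and incomplete enantiocontrol with a non‑aromatic terminator. The fallback replaces the sulfenium initiator by an epoxide; it sets out from 2 and comes back at 5. Acid 2 is mono‑epoxidised at the terminal alkene by Shi epoxidation, using the enantiomer of the Shi ketone that gives the (12S)‑oxirane (the L‑fructose‑derived one), KHSO5 (as 2KHSO5·KHSO4·K2SO4), K2CO3 buffer, MeCN/dimethoxymethane/H2O, 0 °C, run to partial conversion with separation of regioisomers, giving the (12S)‑12,13‑epoxy acid F1. SnCl4 in CH2Cl2 at −78 °C then effects the epoxide‑initiated cation–olefin bicyclisation with acid termination to the 3β‑hydroxy lactone F2. Dess–Martin oxidation gives the 3‑keto lactone F3. KN(SiMe3)2 and PhNTf2 at −78 °C give the 2‑en‑3‑yl triflate F4; the ketone can enolise only towards C2 and is more acidic than the lactone. Pd(OAc)2/PPh3 with Bu3N/HCO2H in DMF at 60 °C reduces the triflate to alkene 5.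

**Step 8 (exo to endo isomerisation).** The risks are partial formation of the tetrasubstituted 8(9)‑ene or stalling. The fallback fixes the alkene position through an enol triflate instead; it sets out from 7 and comes back at 10. Lactone 7 is opened with MeNH(OMe)·HCl/Me3Al to the 8α‑hydroxy Weinreb amide F5. SOCl2/pyridine at −78 °C gives the 8(17)‑ene Weinreb amide F6. Ozonolysis (O3, CH2Cl2/MeOH, −78 °C, then Me2S) gives the 17‑nor 8‑ketone F7. KN(SiMe3)2 and PhNTf2 at −78 °C deprotonate the C7 methylene, not the hindered C9 methine or the amide, to give the 7‑en‑8‑yl triflate F8. Excess MeMgBr with Fe(acac)3 (5 mol%) in THF/NMP at −30 to 0 °C replaces the triflate by methyl with retention of the alkene position and converts the Weinreb amide into the methyl ketone, giving 10.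

**Step 12 (mono‑acylation on the hindered axial O3).** The risks are incomplete ortho ester exchange at the neopentyl axial hydroxyl and 3‑to‑2 acyl migration. The fallback uses stepwise protection and is independent of the ortho ester reagent; it sets out from 15 and comes back at 17. The unhindered equatorial 2α‑OH is silylated selectively (Et3SiCl, imidazole, DMF, −20 °C) to give the 2‑O‑triethylsilyl ether F9. The axial 3α‑OH is then acylated under forcing conditions ((E)‑cinnamoyl chloride, DMAP, pyridine, 60 °C) to give the silyl ether cinnamate F10. HF·pyridine in THF at 0 °C (acidic, so no acyl migration) removes the silyl group to give 17.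

## Further compounds

F1 | step 2 | (4E,8E,12S)-12,13-epoxy-5,9,13-trimethyltetradeca-4,8-dienoic acid | CC1(C)O[C@H]1CC/C(C)=C/CC/C(C)=C/CCC(=O)O
F2 | step 2 | 3β-hydroxy-14,15,16-trinorlabdan-13,8α-olide | O=C1CC[C@H]2[C@](C)(O1)CC[C@H]3C(C)(C)[C@@H](O)CC[C@]23C
F3 | step 2 | 3-oxo-14,15,16-trinorlabdan-13,8α-olide | O=C1CC[C@H]2[C@](C)(O1)CC[C@H]3C(C)(C)C(=O)CC[C@]23C
F4 | step 2 | 3-(trifluoromethylsulfonyloxy)-14,15,16-trinorlabd-2-en-13,8α-olide | O=C1CC[C@H]2[C@](C)(O1)CC[C@H]3C(C)(C)C(OS(=O)(=O)C(F)(F)F)=CC[C@]23C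
F5 | step 8 | 8α-hydroxy-2α,3α-(isopropylidenedioxy)-N-methoxy-N-methyl-14,15,16-trinorlabdan-13-amide | CON(C)C(=O)CC[C@H]1[C@](C)(O)CC[C@H]2C(C)(C)[C@H](OC3(C)C)[C@H](O3)C[C@]12C
F6 | step 8 | 2α,3α-(isopropylidenedioxy)-N-methoxy-N-methyl-14,15,16-trinorlabd-8(17)-en-13-amide | CON(C)C(=O)CC[C@H]1C(=C)CC[C@H]2C(C)(C)[C@H](OC3(C)C)[C@H](O3)C[C@]12C
F7 | step 8 | 2α,3α-(isopropylidenedioxy)-N-methoxy-N-methyl-8-oxo-14,15,16,17-tetranorlabdan-13-amide | CON(C)C(=O)CC[C@H]1C(=O)CC[C@H]2C(C)(C)[C@H](OC3(C)C)[C@H](O3)C[C@]12C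
F8 | step 8 | 2α,3α-(isopropylidenedioxy)-N-methoxy-N-methyl-8-(trifluoromethylsulfonyloxy)-14,15,16,17-tetranorlabd-7-en-13-amide | CON(C)C(=O)CC[C@H]1C(OS(=O)(=O)C(F)(F)F)=CC[C@H]2C(C)(C)[C@H](OC3(C)C)[C@H](O3)C[C@]12C
F9 | step 12 | methyl (13Z)-3α-hydroxy-2α-(triethylsilyloxy)labda-7,13-dien-15-oate | COC(=O)/C=C(/C)CC[C@H]1C(C)=CC[C@H]2C(C)(C)[C@H](O)[C@H](O[Si](CC)(CC)CC)C[C@]12C
F10 | step 12 | methyl (13Z)-3α-[(E)-cinnamoyloxy]-2α-(triethylsilyloxy)labda-7,13-dien-15-oate | COC(=O)/C=C(/C)CC[C@H]1C(C)=CC[C@H]2C(C)(C)[C@H](OC(=O)/C=C/c3ccccc3)[C@H](O[Si](CC)(CC)CC)C[C@]12C
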